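The route rests on disconnecting the O1–C8a aryl ether bond of the pyran ring (ring B). That ring contains a Z-configured C3=C4 double bond, conjugated to ring A at C4a and attached to the oxygen-bearing quaternary centre C2, whose carbon substituents map onto C3 of (S)-linalool. In one operation, visible light and a triplet sensitiser turn an E-styrene into its Z-isomer, and only this isomer lets the C2 alkoxide displace fluoride at C8a, para to a formyl group. The precursor, an E-styrenyl tertiary alcohol with an ortho fluorine, comes from a Heck reaction of silylated 8-hydroxylinalool. The formyl group later becomes the ethylene bridge to the catechol ring.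

Key step: step 4

Remark: chromene numbering is used (O1, C2, C3, C4, C4a, C5 to C8, C8a; ring A = benzo ring, ring B = pyran ring, ring C = catechol ring), and enantiopure (S)-linalool and 3-bromocatechol are taken as purchasable.

Step 1
Reactants: 1 (S)-linalool
Product: 2 (2E,6S)-2,6-dimethylocta-2,7-diene-1,6-diol
Conditions: SeO2 (0.3 equiv), t-BuOOH (2 equiv), salicylic acid (0.1 equiv), CH2Cl2, 0 °C to rt
Reagents that add atoms: selenium dioxide, O=[Se]=O (delivers the hydroxyl oxygen); tert-butyl hydroperoxide, CC(C)(C)OO (re-oxidises the selenium and so restocks that oxygen)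
Why: Riley allylic oxidation (ene reaction followed by a [2,3]-sigmatropic shift) should attack the electron-rich trisubstituted alkene at its E-methyl group and give the E-allylic alcohol, while the monosubstituted vinyl group and the tertiary carbinol are left alone.

Step 2
Reactants: 2 (2E,6S)-2,6-dimethylocta-2,7-diene-1,6-diol
Product: 3 (3S,6E)-8-(tert-butyldimethylsilyloxy)-3,7-dimethylocta-1,6-dien-3-ol
Conditions: TBSCl (1.05 equiv), imidazole (2 equiv), CH2Cl2, 0 °C
Reagents that add atoms: tert-butyldimethylsilyl chloride, CC(C)(C)[Si](C)(C)Cl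
Why: Silyl ether formation with a bulky silyl chloride is much faster at the primary allylic hydroxyl than at the tertiary one, so selective mono-protection is expected.

Step 3
Reactants: 3 (3S,6E)-8-(tert-butyldimethylsilyloxy)-3,7-dimethylocta-1,6-dien-3-ol; 4 3-bromo-4-fluorobenzaldehyde
Product: 5 4-fluoro-3-[(1E,3S,6E)-8-(tert-butyldimethylsilyloxy)-3-hydroxy-3,7-dimethylocta-1,6-dienyl]benzaldehyde
Conditions: Pd(OAc)2 (5 mol%), P(o-tol)3 (10 mol%), Et3N (2.5 equiv), DMF, 90 °C
Reagents that add atoms: none
Why: In this Heck reaction the aryl group should add to the terminal carbon of the vinyl group, and since the carbinol carbon has no hydrogen, syn β-hydride elimination can only go toward the benzylic side and should give the E-styrene, the trisubstituted alkene being too hindered to insert.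

Step 4
Reactants: 5 4-fluoro-3-[(1E,3S,6E)-8-(tert-butyldimethylsilyloxy)-3-hydroxy-3,7-dimethylocta-1,6-dienyl]benzaldehyde
Product: 7 (S)-2-[(E)-5-(tert-butyldimethylsilyloxy)-4-methylpent-3-enyl]-2-methyl-2H-chromene-6-carbaldehyde, via Z-styrenyl carbinol 6 (not isolated)
Conditions: fac-Ir(ppy)3 (1 mol%), blue LEDs (450 nm), degassed THF (0.01 M), rt, to the photostationary state; then KOtBu (1.1 equiv, slow addition as a THF solution), light kept on, rt
Reagents that add atoms: none
Why: Triplet energy transfer from photoexcited fac-Ir(ppy)3 to the planar, conjugated E-styrene of 5 gives a twisted triplet that relaxes to either geometry, and the Z-isomer 6, forced out of planarity by A(1,3) strain between quaternary C2 and the ortho positions of ring A, is a poorer acceptor and should therefore build up against the ground-state preference. After deprotonation, the alkoxide of 6 sits within reach of the fluorine-bearing carbon and should add there to give a Meisenheimer complex that is stabilised by the para formyl group and collapses with loss of fluoride, which forms O1–C8a (addition–elimination, SNAr). The closest known reaction types are the sensitised E-to-Z isomerisation of β-alkyl styrenes by energy transfer and the intramolecular SNAr etherification of acyl-activated aryl fluorides by alkoxides. Ring B closes in a 6-exo-trig addition of the oxygen to the arene carbon. No stereocentre is created, and C2 keeps the configuration of (S)-linalool because none of its four bonds is broken. The step needs Z geometry and intramolecular rather than intermolecular O-arylation; the first is secured by the twisted Z-styrene escaping re-excitation, the second by the fact that only the Z-alkoxide can reach C8a, helped by high dilution and by adding the base only once 6 has accumulated, so that tert-butoxide finds little E-isomer to attack while the light keeps feeding residual E-isomer into the closure.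

Step 5
Reactants: 7 (S)-2-[(E)-5-(tert-butyldimethylsilyloxy)-4-methylpent-3-enyl]-2-methyl-2H-chromene-6-carbaldehyde
Product: 8 (S)-2-[(E)-5-(tert-butyldimethylsilyloxy)-4-methylpent-3-enyl]-2-methyl-6-vinyl-2H-chromene
Conditions: Ph3PCH3Br (1.5 equiv), KOtBu (1.4 equiv), THF, 0 °C to rt
Reagents that add atoms: methyltriphenylphosphonium bromide, C[P+](c1ccccc1)(c1ccccc1)c1ccccc1.[Br-]
Why: Wittig methylenation of a non-enolisable aryl aldehyde with the unstabilised ylide is dependable and should not touch the silyl ether, the chromene or the side-chain alkene.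

Step 6
Reactants: 9 3-bromocatechol (3-bromobenzene-1,2-diol)
Product: 10 1-bromo-2,3-bis(tert-butyldimethylsilyloxy)benzene
Conditions: TBSCl (2.5 equiv), imidazole (5 equiv), DMF, rt
Reagents that add atoms: tert-butyldimethylsilyl chloride, CC(C)(C)[Si](C)(C)Cl
Why: Silylation of phenols under these conditions is routine, and the excess of reagent should also drive the more hindered hydroxyl next to bromine to its silyl ether.

Step 7
Reactants: 8 (S)-2-[(E)-5-(tert-butyldimethylsilyloxy)-4-methylpent-3-enyl]-2-methyl-6-vinyl-2H-chromene; 10 1-bromo-2,3-bis(tert-butyldimethylsilyloxy)benzene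
Product: 12 (S)-6-{2-[2,3-bis(tert-butyldimethylsilyloxy)phenyl]ethyl}-2-[(E)-5-(tert-butyldimethylsilyloxy)-4-methylpent-3-enyl]-2-methyl-2H-chromene, via B-alkyl-9-BBN borane 11 (not isolated)
Conditions: 9-BBN (1.3 equiv), THF, 0 °C to rt; then 10, Pd(OAc)2 (5 mol%), SPhos (10 mol%), K3PO4·H2O (3 equiv), THF, 45 °C
Reagents that add atoms: 9-borabicyclo[3.3.1]nonane (9-BBN), B1C2CCCC1CCC2 (its boron and carbon atoms stay in 11 only; 12 keeps just one hydrogen of it)
Why: Anti-Markovnikov hydroboration with bulky 9-BBN should take only the monosubstituted vinyl group (the C3=C4 bond is shielded by quaternary C2 and the side-chain alkene is trisubstituted), and the primary alkylborane should then couple with the aryl bromide in a B-alkyl Suzuki–Miyaura reaction under a weak, nearly anhydrous base that the aryl silyl ethers tolerate.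

Step 8
Reactants: 12 (S)-6-{2-[2,3-bis(tert-butyldimethylsilyloxy)phenyl]ethyl}-2-[(E)-5-(tert-butyldimethylsilyloxy)-4-methylpent-3-enyl]-2-methyl-2H-chromene
Product: 13 3-{2-[(2S)-2-[(3E)-5-hydroxy-4-methylpent-3-enyl]-2-methyl-2H-chromen-6-yl]ethyl}benzene-1,2-diol (target)
Conditions: TBAF (4 equiv), AcOH (4 equiv), THF, 0 °C to rt, argon
Reagents that add atoms: none
Why: Fluoride-mediated desilylation should remove the two aryl silyl ethers and the primary allylic one in a single operation, and the acetic acid buffer keeps the catechol protonated and spares the chromene and the allylic alcohol both strong acid and strong base.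

Compound list
1 | (S)-linalool, (3S)-3,7-dimethylocta-1,6-dien-3-ol | CC(C)=CCC[C@@](O)(C)C=C | starting material
2 | (2E,6S)-2,6-dimethylocta-2,7-diene-1,6-diol | C/C(=C\CC[C@@](O)(C)C=C)CO | intermediate
3 | (3S,6E)-8-(tert-butyldimethylsilyloxy)-3,7-dimethylocta-1,6-dien-3-ol | C/C(=C\CC[C@@](O)(C)C=C)CO[Si](C)(C)C(C)(C)C | intermediate
4 | 3-bromo-4-fluorobenzaldehyde | O=Cc1ccc(F)c(Br)c1 | starting material
5 | 4-fluoro-3-[(1E,3S,6E)-8-(tert-butyldimethylsilyloxy)-3-hydroxy-3,7-dimethylocta-1,6-dienyl]benzaldehyde | C/C(=C\CC[C@@](O)(C)/C=C/c1cc(C=O)ccc1F)CO[Si](C)(C)C(C)(C)C | intermediate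
6 | 4-fluoro-3-[(1Z,3S,6E)-8-(tert-butyldimethylsilyloxy)-3-hydroxy-3,7-dimethylocta-1,6-dienyl]benzaldehyde (not isolated) | C/C(=C\CC[C@@](O)(C)/C=C\c1cc(C=O)ccc1F)CO[Si](C)(C)C(C)(C)C | intermediate
7 | (S)-2-[(E)-5-(tert-butyldimethylsilyloxy)-4-methylpent-3-enyl]-2-methyl-2H-chromene-6-carbaldehyde | C/C(=C\CC[C@@]1(C)C=Cc2cc(C=O)ccc2O1)CO[Si](C)(C)C(C)(C)C | intermediate
8 | (S)-2-[(E)-5-(tert-butyldimethylsilyloxy)-4-methylpent-3-enyl]-2-methyl-6-vinyl-2H-chromene | C/C(=C\CC[C@@]1(C)C=Cc2cc(C=C)ccc2O1)CO[Si](C)(C)C(C)(C)C | intermediate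
9 | 3-bromocatechol (3-bromobenzene-1,2-diol) | Oc1cccc(Br)c1O | starting material
10 | 1-bromo-2,3-bis(tert-butyldimethylsilyloxy)benzene | CC(C)(C)[Si](C)(C)Oc1cccc(Br)c1O[Si](C)(C)C(C)(C)C | intermediate
11 | 9-{2-[(S)-2-[(E)-5-(tert-butyldimethylsilyloxy)-4-methylpent-3-enyl]-2-methyl-2H-chromen-6-yl]ethyl}-9-borabicyclo[3.3.1]nonane (not isolated) | C/C(=C\CC[C@@]1(C)C=Cc2cc(CCB3C4CCCC3CCC4)ccc2O1)CO[Si](C)(C)C(C)(C)C | intermediate
12 | (S)-6-{2-[2,3-bis(tert-butyldimethylsilyloxy)phenyl]ethyl}-2-[(E)-5-(tert-butyldimethylsilyloxy)-4-methylpent-3-enyl]-2-methyl-2H-chromene | C/C(=C\CC[C@@]1(C)C=Cc2cc(CCc3cccc(O[Si](C)(C)C(C)(C)C)c3O[Si](C)(C)C(C)(C)C)ccc2O1)CO[Si](C)(C)C(C)(C)C | intermediate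
13 | 3-{2-[(2S)-2-[(3E)-5-hydroxy-4-methylpent-3-enyl]-2-methyl-2H-chromen-6-yl]ethyl}benzene-1,2-diol | C/C(=C\CC[C@@]1(C)C=Cc2cc(CCc3cccc(O)c3O)ccc2O1)CO | target

Total step count: 8.
Longest linear sequence: 7 steps (steps 1, 2, 3, 4, 5, 7 and 8, from (S)-linalool); step 6 is a one-step side branch.

Steps most likely to fail

Step 4. The photostationary mixture may stay rich in the E-isomer, tert-butoxide may displace the fluoride intermolecularly before cyclisation, or sensitised electrocyclic opening of the chromene may erode the configuration at C2. The fallback forms the O1–C8a bond first and the C3=C4 bond last, without light; it sets out from 3 (together with 4) and comes back to the route at 7. The potassium alkoxide of 3 (KH, THF, 0 °C) would displace the fluoride of 4 in an intermolecular SNAr reaction to give 3-bromo-4-{[(3S,6E)-8-(tert-butyldimethylsilyloxy)-3,7-dimethylocta-1,6-dien-3-yl]oxy}benzaldehyde F1. Stille coupling with tributyl(vinyl)stannane (Pd(PPh3)4, CuI, CsF, DMF, 45 °C) would give 4-{[(3S,6E)-8-(tert-butyldimethylsilyloxy)-3,7-dimethylocta-1,6-dien-3-yl]oxy}-3-vinylbenzaldehyde F2. Ring-closing metathesis with second-generation Grubbs catalyst (CH2Cl2, 40 °C) would then join the two vinyl groups and release ethylene, the unhindered aryl vinyl group initiating first, and give 7 with C2 untouched.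

Step 7. Transmetalation of the homobenzylic borane may be slow, β-hydride elimination at palladium may return 8, and the basic medium may strip an aryl silyl group from 10 before oxidative addition. The fallback is a base-free Negishi coupling; it sets out from 8 and comes back at 12. Hydroboration of 8 to 11 as above, followed by oxidation (NaBO3·4H2O, THF/H2O, rt), would give 2-{(2S)-2-[(E)-5-(tert-butyldimethylsilyloxy)-4-methylpent-3-enyl]-2-methyl-2H-chromen-6-yl}ethanol F3. Appel-type iodination (I2, PPh3, imidazole, CH2Cl2, 0 °C) would give (S)-2-[(E)-5-(tert-butyldimethylsilyloxy)-4-methylpent-3-enyl]-6-(2-iodoethyl)-2-methyl-2H-chromene F4. Zinc insertion (Zn dust, LiCl, THF, 40 °C) would give {2-[(2S)-2-[(E)-5-(tert-butyldimethylsilyloxy)-4-methylpent-3-enyl]-2-methyl-2H-chromen-6-yl]ethyl}zinc iodide F5, which would couple with 10 (Pd(OAc)2, SPhos, THF, rt) to give 12.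

Step 1. Over-oxidation of the allylic alcohol to the enal, together with incomplete conversion, may leave a mixture that is hard to separate. The fallback builds the E-allylic alcohol by olefination; it sets out from 1 and comes back at 2. Ozonolysis of the more electron-rich trisubstituted alkene (O3, one equivalent, CH2Cl2/MeOH, −78 °C; then Me2S) would give (5S)-5-ethenyl-5-methyloxolan-2-ol F6 as an anomeric mixture. Wittig reaction with ethyl 2-(triphenylphosphoranylidene)propanoate (toluene, 80 °C) would open the lactol to ethyl (2E,6S)-6-hydroxy-2,6-dimethylocta-2,7-dienoate F7, and reduction with i-Bu2AlH (CH2Cl2, −78 °C) would give 2.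

Further compounds
F1 | step 4 | 3-bromo-4-{[(3S,6E)-8-(tert-butyldimethylsilyloxy)-3,7-dimethylocta-1,6-dien-3-yl]oxy}benzaldehyde | C/C(=C\CC[C@@](Oc1ccc(C=O)cc1Br)(C)C=C)CO[Si](C)(C)C(C)(C)C
F2 | step 4 | 4-{[(3S,6E)-8-(tert-butyldimethylsilyloxy)-3,7-dimethylocta-1,6-dien-3-yl]oxy}-3-vinylbenzaldehyde | C/C(=C\CC[C@@](Oc1ccc(C=O)cc1C=C)(C)C=C)CO[Si](C)(C)C(C)(C)C
F3 | step 7 | 2-{(2S)-2-[(E)-5-(tert-butyldimethylsilyloxy)-4-methylpent-3-enyl]-2-methyl-2H-chromen-6-yl}ethanol | C/C(=C\CC[C@@]1(C)C=Cc2cc(CCO)ccc2O1)CO[Si](C)(C)C(C)(C)C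
F4 | step 7 | (S)-2-[(E)-5-(tert-butyldimethylsilyloxy)-4-methylpent-3-enyl]-6-(2-iodoethyl)-2-methyl-2H-chromene | C/C(=C\CC[C@@]1(C)C=Cc2cc(CCI)ccc2O1)CO[Si](C)(C)C(C)(C)C
F5 | step 7 | {2-[(2S)-2-[(E)-5-(tert-butyldimethylsilyloxy)-4-methylpent-3-enyl]-2-methyl-2H-chromen-6-yl]ethyl}zinc iodide | C/C(=C\CC[C@@]1(C)C=Cc2cc(CC[Zn]I)ccc2O1)CO[Si](C)(C)C(C)(C)C
F6 | step 1 | (5S)-5-ethenyl-5-methyloxolan-2-ol (anomeric mixture) | C=C[C@]1(C)CCC(O)O1
F7 | step 1 | ethyl (2E,6S)-6-hydroxy-2,6-dimethylocta-2,7-dienoate | CCOC(=O)/C(C)=C/CC[C@@](O)(C)C=C
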